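**Retrosynthetic overview**
1. The pyranone ring is the only ring formed, and it is formed last but one: O1–C2 by enantioselective oxa-Michael cyclisation of a 2'-hydroxychalcone. The chalcone comes from acetophenone 20 and aldehyde 23 (Claisen–Schmidt).
2. The acetyl group and the single free phenol (future O1) come from an aryl O-carbamate by anionic ortho-Fries rearrangement and MeLi.
3. The C8 side chain is built by two boron 1,2-shifts: a Pd-catalysed conjunctive coupling of aryl iodide 7, vinylmagnesium bromide and alkylboronate 10 makes the ArCH2–C bond and the side-chain stereocentre; a Zweifel olefination then installs the isopropenyl group.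
4. A-ring: resorcinol → bis-MOM ether → Ir C–H borylation/oxidation (third oxygen) → carbamate → directed ortho-iodination.
5. B-ring: resorcinol → Vilsmeier formylation → 4-O-MOM / 2-O-Me. Both benzene rings are bought as resorcinol.

Assumption: the sense of induction of the MandyPhos–Pd catalyst (step 7) and of the oxa-Michael catalyst (step 13) is assigned by analogy; the antipodal ligand/catalyst is used if the opposite sense is found.

**Step 1**
Reactants: 1 resorcinol
Product: 2 1,3-bis(methoxymethoxy)benzene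
Conditions: NaH (2.4 equiv), MOMCl (2.4 equiv), DMF/THF, 0 °C → rt
Reagents that add atoms: chloromethyl methyl ether COCCl
Why: Williamson-type MOM ether formation on both phenols; MOM survives organolithiums, Pd and base and is removed last by mild acid.

**Step 2**
Reactants: 2 1,3-bis(methoxymethoxy)benzene
Product: 4 3,5-bis(methoxymethoxy)phenol, via arylboronate 3 (not isolated)
Conditions: [Ir(OMe)(cod)]2 (1 mol %), dtbpy (2 mol %), B2pin2 (0.55 equiv), THF, 80 °C; then aq. NaOH, H2O2, 0 °C → rt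
Reagents that add atoms: bis(pinacolato)diboron CC1(C)OB(OC1(C)C)B1OC(C)(C)C(C)(C)O1 (boron unit of 3 only); hydrogen peroxide OO (the new O)
Why: Sterically controlled Ir-catalysed C–H borylation reacts only at C5 (the one C–H without an ortho substituent), and peroxide oxidation of the C–B bond installs the third oxygen as the only free OH, which later becomes O1.

**Step 3**
Reactants: 4 3,5-bis(methoxymethoxy)phenol
Product: 5 3,5-bis(methoxymethoxy)phenyl N,N-diethylcarbamate
Conditions: NaH, ClC(O)NEt2, THF, 0 °C → rt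
Reagents that add atoms: N,N-diethylcarbamoyl chloride CCN(CC)C(Cl)=O
Why: O-carbamoylation turns the unique phenol into the strongest ortho-directing group, which is used twice (iodination here, anionic Fries in step 9).

**Step 4**
Reactants: 5 3,5-bis(methoxymethoxy)phenyl N,N-diethylcarbamate
Product: 7 2-iodo-3,5-bis(methoxymethoxy)phenyl N,N-diethylcarbamate, via aryllithium 6 (not isolated)
Conditions: s-BuLi (1.1 equiv), TMEDA, THF, −78 °C, 1 h; I2, −78 °C
Reagents that add atoms: sec-butyllithium CCC(C)[Li] (Li of 6 only); iodine II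
Why: Directed ortho-metalation: the carbamate C=O delivers s-BuLi to the position between OCb and OMOM (kinetically preferred at −78 °C over the site between the two OMOM groups, and no Fries shift at this temperature), and iodine traps the aryllithium.

**Step 5**
Reactants: 8 2-methylbut-3-en-2-ol
Product: 9 triethyl[(2-methylbut-3-en-2-yl)oxy]silane
Conditions: TESOTf, 2,6-lutidine, CH2Cl2, −78 → 0 °C
Reagents that add atoms: triethylsilyl trifluoromethanesulfonate CC[Si](CC)(CC)OS(=O)(=O)C(F)(F)F
Why: Silylation of the tertiary alcohol so that its alkoxide cannot interfere with boron 'ate' chemistry; the TES group is lost in the final acid step.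

**Step 6**
Reactants: 9 triethyl[(2-methylbut-3-en-2-yl)oxy]silane
Product: 10 triethyl{[2-methyl-4-(4,4,5,5-tetramethyl-1,3,2-dioxaborolan-2-yl)butan-2-yl]oxy}silane
Conditions: HBpin (1.2 equiv), [Ir(cod)Cl]2 (1.5 mol %), dppm (3 mol %), CH2Cl2, rt
Reagents that add atoms: pinacolborane B1OC(C)(C)C(C)(C)O1
Why: Ir-catalysed anti-Markovnikov hydroboration of the monosubstituted alkene places boron only on the terminal carbon.

**Step 7**
Reactants: 10 triethyl{[2-methyl-4-(4,4,5,5-tetramethyl-1,3,2-dioxaborolan-2-yl)butan-2-yl]oxy}silane; 11 vinylmagnesium bromide; 7 2-iodo-3,5-bis(methoxymethoxy)phenyl N,N-diethylcarbamate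
Product: 13 2-{(2R)-5-methyl-2-(4,4,5,5-tetramethyl-1,3,2-dioxaborolan-2-yl)-5-[(triethylsilyl)oxy]hexyl}-3,5-bis(methoxymethoxy)phenyl N,N-diethylcarbamate, via vinylboronate complex 12 (not isolated)
Conditions: 10 + 11, THF, 0 °C → rt; then 7, Pd(OAc)2 (3 mol %), (Rp,Rp)-MandyPhos (3.6 mol %), NaOTf (2.4 equiv), THF/DMSO 4:1, 40–60 °C
Reagents that add atoms: none
Why: Pd-catalysed enantioselective conjunctive cross-coupling: ArPd(II) from 7 activates the vinyl group of 'ate' complex 12, the alkyl group makes a 1,2-metallate shift from boron to the internal carbon anti to Pd, and reductive elimination forms the Ar–CH2 bond, with the chiral bisphosphine fixing the boron-bearing centre as R.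

**Step 8**
Reactants: 13 the (R)-sec-boronate from step 7; 14 2-bromopropene
Product: 18 3,5-bis(methoxymethoxy)-2-{(2R)-5-methyl-2-(prop-1-en-2-yl)-5-[(triethylsilyl)oxy]hexyl}phenyl N,N-diethylcarbamate, via isopropenyllithium 15 (not isolated), via isopropenylboronate complex 16 (not isolated), via iodoboronate 17 (not isolated)
Conditions: 14 (1.5 equiv), t-BuLi (3.0 equiv), THF, −78 °C; add 13, −78 °C; I2 (1.2 equiv), MeOH, −78 °C; NaOMe, −78 °C → rt; Na2S2O3
Reagents that add atoms: tert-butyllithium CC(C)(C)[Li] (Li of 15 and 16 only); iodine II (I of 17 only)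
Why: Zweifel olefination: iodonium formation on complex 16 triggers a stereoretentive 1,2-metallate shift of the secondary alkyl group, and methoxide-induced anti elimination of B and I gives the isopropenyl group, so the R centre from step 7 is carried over unchanged.

**Step 9**
Reactants: 18 the isopropenyl aryl carbamate from step 8
Product: 20 1-[2-hydroxy-4,6-bis(methoxymethoxy)-3-{(2R)-5-methyl-2-(prop-1-en-2-yl)-5-[(triethylsilyl)oxy]hexyl}phenyl]ethan-1-one, via lithium phenolate amide 19 (not isolated)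
Conditions: s-BuLi (1.2 equiv), TMEDA, THF, −78 °C → rt; then MeLi (4 equiv), 0 °C → rt; H2O
Reagents that add atoms: sec-butyllithium CCC(C)[Li] (Li of 19 only); methyllithium C[Li]
Why: Anionic ortho-Fries rearrangement (lithiation at the only free position next to the carbamate, then 1,3 O→C carbamoyl shift) frees exactly the phenol flanked by side chain and acyl carbon (future O1), and MeLi adds once to the chelated amide to give the methyl ketone on quench.

**Step 10**
Reactants: 1 resorcinol
Product: 21 2,4-dihydroxybenzaldehyde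
Conditions: POCl3, DMF, MeCN, −15 °C → rt; then H2O, 50 °C
Reagents that add atoms: N,N-dimethylformamide CN(C)C=O (formyl C); water O (formyl O)
Why: Vilsmeier–Haack formylation of resorcinol para to one OH and ortho to the other gives the 2,4-dihydroxybenzaldehyde pattern.

**Step 11**
Reactants: 21 2,4-dihydroxybenzaldehyde
Product: 23 2-methoxy-4-(methoxymethoxy)benzaldehyde, via mono-MOM aldehyde 22 (not isolated)
Conditions: K2CO3 (3 equiv), MOMCl (1.05 equiv), acetone, 0 °C → rt; then MeI (3 equiv), reflux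
Reagents that add atoms: chloromethyl methyl ether COCCl; iodomethane CI
Why: Sequential Williamson alkylations: the free 4-OH reacts first with MOMCl while the 2-OH is held by its hydrogen bond to CHO, and the 2-OH is then methylated on heating.

**Step 12**
Reactants: 20 the acetophenone from step 9; 23 2-methoxy-4-(methoxymethoxy)benzaldehyde
Product: 24 (2E)-1-[2-hydroxy-4,6-bis(methoxymethoxy)-3-{(2R)-5-methyl-2-(prop-1-en-2-yl)-5-[(triethylsilyl)oxy]hexyl}phenyl]-3-[2-methoxy-4-(methoxymethoxy)phenyl]prop-2-en-1-one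
Conditions: KOH (10 equiv), EtOH/H2O, rt, 48 h; cold neutral work-up
Reagents that add atoms: none
Why: Claisen–Schmidt condensation (aldol/dehydration) gives the E-chalcone, and because only the 2'-OH next to the side chain is free, only cyclisation to the 8-substituted flavanone is possible later.

**Step 13**
Reactants: 24 the chalcone from step 12
Product: 25 (2S)-2-[2-methoxy-4-(methoxymethoxy)phenyl]-5,7-bis(methoxymethoxy)-8-{(2R)-5-methyl-2-(prop-1-en-2-yl)-5-[(triethylsilyl)oxy]hexyl}-2,3-dihydro-4H-chromen-4-one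
Conditions: tert-leucine-derived thiourea–iminophosphorane (BIMP) catalyst (10 mol %), toluene, 0 °C
Reagents that add atoms: none
Why: Proposed new method: enantioselective 6-endo oxa-Michael cyclisation of an unactivated 2'-hydroxychalcone by a bifunctional iminophosphorane–thiourea superbase, in which the iminophosphorane fully deprotonates the chelated phenol (breaking the OH···O=C bond that makes these substrates sluggish), the thiourea binds the enone carbonyl of the resulting ion pair and the chiral pocket exposes one β-face so that O1 adds to give 2S under catalyst control, the 6'-OMOM group makes the flavanone the thermodynamic sink and 0 °C limits retro-Michael erosion; the closest known reactions are amine–thiourea-catalysed oxa-Michael cyclisations of α-carboxy-activated 2'-hydroxychalcones and iminophosphorane-catalysed oxa-Michael additions of alcohols to enoates.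

**Step 14**
Reactants: 25 the protected flavanone from step 13
Product: 26 (2S)-5,7-dihydroxy-2-(4-hydroxy-2-methoxyphenyl)-8-[(2R)-5-hydroxy-5-methyl-2-(prop-1-en-2-yl)hexyl]-2,3-dihydro-4H-chromen-4-one (target)
Conditions: 3 M aq. HCl/MeOH (1:5), ≤40 °C
Reagents that add atoms: none
Why: Acid-catalysed acetal exchange and silyl ether methanolysis remove the three MOM groups and the TES group in one operation, with dilute acid at ≤40 °C so that the isopropenyl group, the tertiary alcohol and C2 are not touched.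

**Compound list**
1 | resorcinol | Oc1cccc(O)c1 | starting material
2 | 1,3-bis(methoxymethoxy)benzene | COCOc1cccc(OCOC)c1 | intermediate
3 | 2-[3,5-bis(methoxymethoxy)phenyl]-4,4,5,5-tetramethyl-1,3,2-dioxaborolane | COCOc1cc(OCOC)cc(c1)B1OC(C)(C)C(C)(C)O1 | intermediate
4 | 3,5-bis(methoxymethoxy)phenol | COCOc1cc(O)cc(OCOC)c1 | intermediate
5 | 3,5-bis(methoxymethoxy)phenyl N,N-diethylcarbamate | CCN(CC)C(=O)Oc1cc(OCOC)cc(OCOC)c1 | intermediate
6 | {2-[(diethylcarbamoyl)oxy]-4,6-bis(methoxymethoxy)phenyl}lithium | CCN(CC)C(=O)Oc1cc(OCOC)cc(OCOC)c1[Li] | intermediate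
7 | 2-iodo-3,5-bis(methoxymethoxy)phenyl N,N-diethylcarbamate | CCN(CC)C(=O)Oc1cc(OCOC)cc(OCOC)c1I | intermediate
8 | 2-methylbut-3-en-2-ol | C=CC(C)(C)O | starting material
9 | triethyl[(2-methylbut-3-en-2-yl)oxy]silane | C=CC(C)(C)O[Si](CC)(CC)CC | intermediate
10 | triethyl{[2-methyl-4-(4,4,5,5-tetramethyl-1,3,2-dioxaborolan-2-yl)butan-2-yl]oxy}silane | CC[Si](CC)(CC)OC(C)(C)CCB1OC(C)(C)C(C)(C)O1 | intermediate
11 | vinylmagnesium bromide | C=C[Mg]Br | starting material
12 | bromomagnesium ethenyl[3-methyl-3-(triethylsilyloxy)butyl](pinacolato)borate | CC[Si](CC)(CC)OC(C)(C)CC[B-]1(C=C)OC(C)(C)C(C)(C)O1.[Mg+]Br | intermediate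
13 | 2-{(2R)-5-methyl-2-(4,4,5,5-tetramethyl-1,3,2-dioxaborolan-2-yl)-5-[(triethylsilyl)oxy]hexyl}-3,5-bis(methoxymethoxy)phenyl N,N-diethylcarbamate | CCN(CC)C(=O)Oc1cc(OCOC)cc(OCOC)c1C[C@H](B1OC(C)(C)C(C)(C)O1)CCC(C)(C)O[Si](CC)(CC)CC | intermediate
14 | 2-bromopropene | C=C(C)Br | starting material
15 | isopropenyllithium (prop-1-en-2-yllithium) | C=C(C)[Li] | intermediate
16 | lithium isopropenyl 'ate' complex of 13 (R at the B-bearing carbon) | CCN(CC)C(=O)Oc1cc(OCOC)cc(OCOC)c1C[C@H]([B-]1(C(C)=C)OC(C)(C)C(C)(C)O1)CCC(C)(C)O[Si](CC)(CC)CC.[Li+] | intermediate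
17 | 2-{(2R)-2-[1-iodo-2-(4,4,5,5-tetramethyl-1,3,2-dioxaborolan-2-yl)propan-2-yl]-5-methyl-5-[(triethylsilyl)oxy]hexyl}-3,5-bis(methoxymethoxy)phenyl N,N-diethylcarbamate (epimers at the B-bearing carbon) | CCN(CC)C(=O)Oc1cc(OCOC)cc(OCOC)c1C[C@H](C(C)(CI)B1OC(C)(C)C(C)(C)O1)CCC(C)(C)O[Si](CC)(CC)CC | intermediate
18 | 3,5-bis(methoxymethoxy)-2-{(2R)-5-methyl-2-(prop-1-en-2-yl)-5-[(triethylsilyl)oxy]hexyl}phenyl N,N-diethylcarbamate | CCN(CC)C(=O)Oc1cc(OCOC)cc(OCOC)c1C[C@H](C(C)=C)CCC(C)(C)O[Si](CC)(CC)CC | intermediate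
19 | lithium 2-(diethylcarbamoyl)-3,5-bis(methoxymethoxy)-6-{(2R)-5-methyl-2-(prop-1-en-2-yl)-5-[(triethylsilyl)oxy]hexyl}phenolate | CCN(CC)C(=O)c1c(O[Li])c(C[C@H](C(C)=C)CCC(C)(C)O[Si](CC)(CC)CC)c(OCOC)cc1OCOC | intermediate
20 | 1-[2-hydroxy-4,6-bis(methoxymethoxy)-3-{(2R)-5-methyl-2-(prop-1-en-2-yl)-5-[(triethylsilyl)oxy]hexyl}phenyl]ethan-1-one | CC(=O)c1c(O)c(C[C@H](C(C)=C)CCC(C)(C)O[Si](CC)(CC)CC)c(OCOC)cc1OCOC | intermediate
21 | 2,4-dihydroxybenzaldehyde | O=Cc1ccc(O)cc1O | intermediate
22 | 2-hydroxy-4-(methoxymethoxy)benzaldehyde | COCOc1ccc(C=O)c(O)c1 | intermediate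
23 | 2-methoxy-4-(methoxymethoxy)benzaldehyde | COCOc1ccc(C=O)c(OC)c1 | intermediate
24 | (2E)-1-[2-hydroxy-4,6-bis(methoxymethoxy)-3-{(2R)-5-methyl-2-(prop-1-en-2-yl)-5-[(triethylsilyl)oxy]hexyl}phenyl]-3-[2-methoxy-4-(methoxymethoxy)phenyl]prop-2-en-1-one | COCOc1ccc(/C=C/C(=O)c2c(O)c(C[C@H](C(C)=C)CCC(C)(C)O[Si](CC)(CC)CC)c(OCOC)cc2OCOC)c(OC)c1 | intermediate
25 | (2S)-2-[2-methoxy-4-(methoxymethoxy)phenyl]-5,7-bis(methoxymethoxy)-8-{(2R)-5-methyl-2-(prop-1-en-2-yl)-5-[(triethylsilyl)oxy]hexyl}-2,3-dihydro-4H-chromen-4-one | C=C(C)[C@H](CCC(C)(C)O[Si](CC)(CC)CC)Cc1c(OCOC)cc(OCOC)c2c1O[C@H](c1ccc(OCOC)cc1OC)CC2=O | intermediate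
26 | (2S)-5,7-dihydroxy-2-(4-hydroxy-2-methoxyphenyl)-8-[(2R)-5-hydroxy-5-methyl-2-(prop-1-en-2-yl)hexyl]-2,3-dihydro-4H-chromen-4-one | C=C(C)[C@H](CCC(C)(C)O)Cc1c(O)cc(O)c2c1O[C@H](c1ccc(O)cc1OC)CC2=O | target

**Step count**
Total steps: 14. Longest linear sequence: 10 (steps 1, 2, 3, 4, 7, 8, 9, 12, 13, 14).

**Three steps most likely to fail**

Step 13 (the proposed new reaction). The chalcone is strongly chelated, its β-aryl group is electron-rich and ortho-substituted, and the same base can catalyse retro-Michael erosion of ee. Fallback with known chemistry, setting out from 24: sodium acetate in refluxing ethanol cyclises 24 without stereocontrol to a roughly 1:1 mixture of 25 and its 2R epimer F7. Asymmetric transfer hydrogenation with RuCl[(R,R)-TsDPEN](p-cymene) and HCO2H/Et3N then acts as a kinetic resolution: it reduces the 2R epimer F7 much faster, to the cis-flavan-4-ol F8, and leaves the 2S ketone, which is separated by chromatography (at most 50 %). The route is rejoined at 25.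

Step 7. The aryl iodide is electron-rich and flanked by two ortho oxygen substituents, so ArPd(II) capture of the 'ate' complex may be slow and direct vinyl transfer or low ee may result. Fallback by reagent-controlled lithiation–borylation, setting out from 7 and 10: iodine–magnesium exchange on 7 (i-PrMgCl·LiCl, THF, −40 °C) and trapping with ClCH2Bpin (1,2-aryl shift on warming) gives the benzylboronate F1. In parallel, 10 is homologated with LiCH2Cl (BrCH2Cl, n-BuLi, −78 °C, Matteson) to the boronate F2, oxidised (NaOH, H2O2) to the alcohol F3 and acylated with 2,4,6-triisopropylbenzoyl chloride (pyridine, DMAP) to the TIB ester F4. F4 is lithiated with s-BuLi/(−)-sparteine (Et2O, −78 °C, pro-S hydrogen), F1 is added, and the 'ate' complex rearranges (MgBr2·OEt2, warm) with inversion at the carbenoid carbon to give the R boronate. The route is rejoined at 13.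

Step 9. MeLi must add to a hindered, doubly ortho-substituted diethylamide in the same pot, and benzylic lithiation could compete with the Fries step. Fallback setting out from 18: lithiation with s-BuLi/TMEDA at −78 °C is quenched cold with N-methoxy-N-methylacetamide, which keeps the carbamate and gives the ketone F5. Claisen–Schmidt condensation of F5 with 23 (KOH, EtOH, rt) gives the chalcone carbamate F6. Continued heating with KOH in EtOH/H2O (70 °C) hydrolyses the carbamate, now activated by the ortho acyl group, and the route is rejoined at 24.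

Further compounds
F1 | step 7 | 3,5-bis(methoxymethoxy)-2-[(4,4,5,5-tetramethyl-1,3,2-dioxaborolan-2-yl)methyl]phenyl N,N-diethylcarbamate | CCN(CC)C(=O)Oc1cc(OCOC)cc(OCOC)c1CB1OC(C)(C)C(C)(C)O1
F2 | step 7 | triethyl{[2-methyl-5-(4,4,5,5-tetramethyl-1,3,2-dioxaborolan-2-yl)pentan-2-yl]oxy}silane | CC[Si](CC)(CC)OC(C)(C)CCCB1OC(C)(C)C(C)(C)O1
F3 | step 7 | 4-methyl-4-[(triethylsilyl)oxy]pentan-1-ol | CC[Si](CC)(CC)OC(C)(C)CCCO
F4 | step 7 | 4-methyl-4-[(triethylsilyl)oxy]pentyl 2,4,6-triisopropylbenzoate | CC[Si](CC)(CC)OC(C)(C)CCCOC(=O)c1c(C(C)C)cc(C(C)C)cc1C(C)C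
F5 | step 9 | 2-acetyl-3,5-bis(methoxymethoxy)-6-{(2R)-5-methyl-2-(prop-1-en-2-yl)-5-[(triethylsilyl)oxy]hexyl}phenyl N,N-diethylcarbamate | CCN(CC)C(=O)Oc1c(C(C)=O)c(OCOC)cc(OCOC)c1C[C@H](C(C)=C)CCC(C)(C)O[Si](CC)(CC)CC
F6 | step 9 | 2-{(2E)-3-[2-methoxy-4-(methoxymethoxy)phenyl]prop-2-enoyl}-3,5-bis(methoxymethoxy)-6-{(2R)-5-methyl-2-(prop-1-en-2-yl)-5-[(triethylsilyl)oxy]hexyl}phenyl N,N-diethylcarbamate | CCN(CC)C(=O)Oc1c(C(=O)/C=C/c2ccc(OCOC)cc2OC)c(OCOC)cc(OCOC)c1C[C@H](C(C)=C)CCC(C)(C)O[Si](CC)(CC)CC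
F7 | step 13 | (2R)-2-[2-methoxy-4-(methoxymethoxy)phenyl]-5,7-bis(methoxymethoxy)-8-{(2R)-5-methyl-2-(prop-1-en-2-yl)-5-[(triethylsilyl)oxy]hexyl}-2,3-dihydro-4H-chromen-4-one | C=C(C)[C@H](CCC(C)(C)O[Si](CC)(CC)CC)Cc1c(OCOC)cc(OCOC)c2c1O[C@@H](c1ccc(OCOC)cc1OC)CC2=O
F8 | step 13 | (2R,4R)-2-[2-methoxy-4-(methoxymethoxy)phenyl]-5,7-bis(methoxymethoxy)-8-{(2R)-5-methyl-2-(prop-1-en-2-yl)-5-[(triethylsilyl)oxy]hexyl}-3,4-dihydro-2H-chromen-4-ol | C=C(C)[C@H](CCC(C)(C)O[Si](CC)(CC)CC)Cc1c(OCOC)cc(OCOC)c2c1O[C@@H](c1ccc(OCOC)cc1OC)C[C@H]2O
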